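**Plan**

Numbering (indenone): C1 ketone, C2 (CO2Me), C3 (C16H33), C3a, C4 (CO2Me), C5 (C16H33), C6, C7 (CO2H), C7a; ring A is the cyclopentenone, ring B the cyclohexene.
Retrosynthesis: the acid is freed from a racemate and a tert-butyl ester; the C4–H and C7–H bonds are cut (1,4-addition of H2 to a ring B 1,3-diene); then C1–C2, C3a–C7a and C4=C5 are cut together, which leaves keto diester 14 and phosphonodienoate 9, both made from one C18 keto acetal 4.
Enabling feature: ring A is a vinylogous β-keto ester, so C1–C2 is a Dieckmann bond; C7a (α to C1) and C3a (β to the C4 ester once C4=C5 is a double bond) are a Michael donor/acceptor pair, and the phosphoryl group that activates C3a then closes ring B by olefination of the C5 ketone.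
Forward: two open chains are joined in step 8, where the ring-fusion bond forms first, ring B closes second and ring A last; H2 addition, ester cleavage and resolution follow.
Stereochemistry: C3a/C7a become cis through ring strain (racemic); C4/C7 arise by delivery of both hydrogens of H2 to the convex face of the cis-fused diene; the absolute configuration comes from crystallisation of the 1-phenylethylammonium salt.

Key step: step 8

Assumption: the salt of the (3aR,4R,7R,7aS)-acid with one enantiomer of 1-phenylethylamine is taken as the less soluble diastereomer; that enantiomer is meant in step 11.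

**Route**

Step 1
Reactants: 1 1-bromohexadecane; 2 ethyl 2,2-diethoxyacetate
Product: 4 1,1-diethoxyoctadecan-2-one, via hexadecylmagnesium bromide 3 (not isolated)
Conditions: Mg, THF, 40 °C; then 2, THF, −78 °C; H2O
Reagents that add atoms: none
Why: Grignard acylation; the α-alkoxy-chelated magnesium hemiketal should survive at −78 °C and collapse to the ketone only on work-up, so a single addition is expected.

Step 2
Reactants: 4 1,1-diethoxyoctadecan-2-one; 5 methyl 2-(dimethoxyphosphoryl)acetate
Product: 6 methyl (2E)-3-(diethoxymethyl)nonadec-2-enoate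
Conditions: NaH, THF, 0 °C → reflux
Reagents that add atoms: none
Why: Horner–Wadsworth–Emmons olefination of an α,α-dialkoxy ketone; the E/Z mixture is used as such because this double-bond geometry is lost in the dienolate of step 8.

Step 3
Reactants: 6 methyl (2E)-3-(diethoxymethyl)nonadec-2-enoate
Product: 7 methyl (2E)-3-formylnonadec-2-enoate
Conditions: Amberlyst-15, acetone/H2O, rt
Reagents that add atoms: water, O
Why: acid-catalysed acetal hydrolysis, under which the methyl ester and the enoate should be inert.

Step 4
Reactants: 7 methyl (2E)-3-formylnonadec-2-enoate; 8 methyl 2-(diethoxyphosphoryl)acetate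
Product: 9 dimethyl (4E)-2-(diethoxyphosphoryl)-4-hexadecylhexa-2,4-dienedioate
Conditions: piperidine (10 mol %), AcOH (20 mol %), toluene, reflux, azeotropic removal of water
Reagents that add atoms: none
Why: Knoevenagel condensation of a non-enolisable aldehyde; without a strong base the phosphoryl group stays, and the geometry of the new C2=C3 bond is irrelevant because C2 becomes a carbanion in step 8.

Step 5
Reactants: 4 1,1-diethoxyoctadecan-2-one
Product: 10 2-oxooctadecanal
Conditions: HCO2H/H2O (9:1), 40 °C; azeotropic drying with toluene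
Reagents that add atoms: water, O
Why: acid hydrolysis of an α-keto acetal; the keto aldehyde (partly as hydrate) is used crude.

Step 6
Reactants: 11 tert-butyl 2-(diethoxyphosphoryl)acetate; 12 methyl 2-bromoacetate
Product: 13 1-tert-butyl 4-methyl 2-(diethoxyphosphoryl)butanedioate
Conditions: NaH, THF, 0 °C; then 12, 0 °C → rt
Reagents that add atoms: none
Why: SN2 C-alkylation of the sodium phosphonoacetate; the new stereocenter is racemic and disappears in step 7.

Step 7
Reactants: 13 1-tert-butyl 4-methyl 2-(diethoxyphosphoryl)butanedioate; 10 2-oxooctadecanal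
Product: 14 1-tert-butyl 4-methyl (2E)-2-(2-oxooctadecylidene)butanedioate
Conditions: NaH, THF, 0 °C; then 10, −78 → 0 °C
Reagents that add atoms: none
Why: Horner–Wadsworth–Emmons olefination, chemoselective for the aldehyde of the 1,2-dicarbonyl compound; the E isomer places the acyl group cis to the CH2CO2Me arm, and double-bond isomers converge through the common dienolate in step 8.

Step 8
Reactants: 14 1-tert-butyl 4-methyl (2E)-2-(2-oxooctadecylidene)butanedioate; 9 dimethyl (4E)-2-(diethoxyphosphoryl)-4-hexadecylhexa-2,4-dienedioate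
Product: 17 rac-(3aS,7aS)-7-tert-butyl 2,4-dimethyl 3,5-dihexadecyl-1-oxo-3a,7a-dihydro-1H-indene-2,4,7-tricarboxylate, via phosphonate Michael adduct 15 (not isolated), via cyclohexadiene tetraester 16 (not isolated)
Conditions: KN(SiMe3)2 (1.05 equiv), THF, −78 °C; 9, −78 → 0 °C; KN(SiMe3)2 (1.2 equiv), −78 → 0 °C; AcOH, −78 °C
Reagents that add atoms: none
Why: KN(SiMe3)2 removes the CH2 proton of 14 that is α to the methyl ester and vinylogous to the ketone, and the dienolate adds through that carbon to C3 of 9 (β to phosphoryl and ester), which makes the C3a–C7a bond and a phosphonoacetate carbanion (Michael addition, 15). This carbanion attacks the ketone and loses diethyl phosphate (intramolecular Horner–Wadsworth–Emmons reaction, 6-exo-trig addition to C=O) to close ring B as cyclohexa-1,3-diene 16; the closest known reaction type is the Michael-initiated Horner–Wadsworth–Emmons annulation of 2-phosphonoacrylates with ketone enolates. The second portion of base removes the doubly allylic C3a–H of 16, and the dienolate attacks through C2 the only saturated methyl ester (on C7a), which closes ring A by Dieckmann condensation (5-exo-trig, enolate exocyclic) and forms C1–C2; methoxide leaves and the product rests as its vinylogous β-keto ester enolate. The two new stereocenters C3a and C7a become cis because a trans fusion of a cyclopentenone to a cyclohexadiene is highly strained, so protonation on work-up should give only the cis-fused racemate. The step needs attack of the dienolate of 14 through the carbon next to the ester (only that adduct can reach a six-membered ring, and the Michael step is reversible), acylation at C1 and not at the conjugated C4 ester or the tert-butyl ester, and no migration of the ring-fusion hydrogens that would aromatise ring B; the aprotic medium, the lack of a proton shuttle and the cold acetic acid quench should secure the last point.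

Step 9
Reactants: 17 rac-(3aS,7aS)-7-tert-butyl 2,4-dimethyl 3,5-dihexadecyl-1-oxo-3a,7a-dihydro-1H-indene-2,4,7-tricarboxylate
Product: 18 rac-(3aR,4R,7R,7aS)-7-tert-butyl 2,4-dimethyl 3,5-dihexadecyl-1-oxo-3a,4,7,7a-tetrahydro-1H-indene-2,4,7-tricarboxylate
Conditions: H2 (50 bar), (η6-naphthalene)Cr(CO)3 (20 mol %), THF, 40 °C
Reagents that add atoms: none
Why: arene-Cr(CO)3-catalysed 1,4-hydrogenation of a conjugated diene; the s-cis diene of ring B should bind the Cr(CO)3 fragment on the convex face (the face of H3a and H7a) and receive both hydrogens at C4 and C7 from that face, which sets these two stereocenters cis to the ring-fusion hydrogens and leaves the isolated C5=C6 bond and the tetrasubstituted C2=C3 bond, which is no 1,3-diene.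

Step 10
Reactants: 18 rac-(3aR,4R,7R,7aS)-7-tert-butyl 2,4-dimethyl 3,5-dihexadecyl-1-oxo-3a,4,7,7a-tetrahydro-1H-indene-2,4,7-tricarboxylate
Product: 19 rac-(3aR,4R,7R,7aS)-3,5-dihexadecyl-2,4-bis(methoxycarbonyl)-1-oxo-3a,4,7,7a-tetrahydro-1H-indene-7-carboxylic acid
Conditions: TFA/CH2Cl2 (1:4), 0 °C → rt
Reagents that add atoms: none
Why: acidolysis of the tert-butyl ester through the tert-butyl cation; the methyl esters and the base-sensitive stereocenters at C4, C7 and C7a should be untouched by anhydrous acid.

Step 11
Reactants: 19 rac-(3aR,4R,7R,7aS)-3,5-dihexadecyl-2,4-bis(methoxycarbonyl)-1-oxo-3a,4,7,7a-tetrahydro-1H-indene-7-carboxylic acid; 20 1-phenylethylamine (the enantiomer that crystallises with the (3aR,4R,7R,7aS)-acid, chosen by trial)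
Product: 21 1-phenylethylammonium (3aR,4R,7R,7aS)-3,5-dihexadecyl-2,4-bis(methoxycarbonyl)-1-oxo-3a,4,7,7a-tetrahydro-1H-indene-7-carboxylate
Conditions: 20 (1.0 equiv), EtOAc, rt → 0 °C; recrystallisation from EtOAc/heptane
Reagents that add atoms: none
Why: classical resolution by fractional crystallisation of diastereomeric ammonium carboxylates; salt formation is immediate, so the protonated amine should not add to the enone.

Step 12
Reactants: 21 1-phenylethylammonium (3aR,4R,7R,7aS)-3,5-dihexadecyl-2,4-bis(methoxycarbonyl)-1-oxo-3a,4,7,7a-tetrahydro-1H-indene-7-carboxylate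
Product: 22 (3aR,4R,7R,7aS)-3,5-dihexadecyl-2,4-bis(methoxycarbonyl)-1-oxo-3a,4,7,7a-tetrahydro-1H-indene-7-carboxylic acid
Conditions: 1 M HCl (aq), EtOAc, 0 °C
Reagents that add atoms: none
Why: protonation of the carboxylate under cold dilute acid, which should not touch any stereocenter.

**Compound list**

1 | 1-bromohexadecane | CCCCCCCCCCCCCCCCBr | starting material
2 | ethyl 2,2-diethoxyacetate | CCOC(=O)C(OCC)OCC | starting material
3 | hexadecylmagnesium bromide (not isolated) | CCCCCCCCCCCCCCCC[Mg]Br | intermediate
4 | 1,1-diethoxyoctadecan-2-one | CCCCCCCCCCCCCCCCC(=O)C(OCC)OCC | intermediate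
5 | methyl 2-(dimethoxyphosphoryl)acetate | COC(=O)CP(=O)(OC)OC | starting material
6 | methyl (2E)-3-(diethoxymethyl)nonadec-2-enoate (E drawn; the Z isomer is carried along) | CCCCCCCCCCCCCCCC/C(=C\C(=O)OC)C(OCC)OCC | intermediate
7 | methyl (2E)-3-formylnonadec-2-enoate | CCCCCCCCCCCCCCCC/C(C=O)=C\C(=O)OC | intermediate
8 | methyl 2-(diethoxyphosphoryl)acetate | CCOP(=O)(CC(=O)OC)OCC | starting material
9 | dimethyl (4E)-2-(diethoxyphosphoryl)-4-hexadecylhexa-2,4-dienedioate (C2=C3 geometry not defined) | CCCCCCCCCCCCCCCC/C(=C\C(=O)OC)C=C(C(=O)OC)P(=O)(OCC)OCC | intermediate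
10 | 2-oxooctadecanal | CCCCCCCCCCCCCCCCC(=O)C=O | intermediate
11 | tert-butyl 2-(diethoxyphosphoryl)acetate | CCOP(=O)(CC(=O)OC(C)(C)C)OCC | starting material
12 | methyl 2-bromoacetate | COC(=O)CBr | starting material
13 | 1-tert-butyl 4-methyl 2-(diethoxyphosphoryl)butanedioate (racemic) | CCOP(=O)(OCC)C(CC(=O)OC)C(=O)OC(C)(C)C | intermediate
14 | 1-tert-butyl 4-methyl (2E)-2-(2-oxooctadecylidene)butanedioate | CCCCCCCCCCCCCCCCC(=O)/C=C(\CC(=O)OC)C(=O)OC(C)(C)C | intermediate
15 | 2-tert-butyl 3,5-dimethyl (1E)-5-(diethoxyphosphoryl)-1-heptadecanoyl-4-[(2E)-1-methoxy-1-oxononadec-2-en-3-yl]pent-1-ene-2,3,5-tricarboxylate (mixture of diastereomers; present as its potassium salt; not isolated) | CCCCCCCCCCCCCCCCC(=O)/C=C(/C(=O)OC(C)(C)C)C(C(=O)OC)C(/C(CCCCCCCCCCCCCCCC)=C/C(=O)OC)C(C(=O)OC)P(=O)(OCC)OCC | intermediate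
16 | 1-tert-butyl 4,6-dimethyl 3-hexadecyl-5-[(2E)-1-methoxy-1-oxononadec-2-en-3-yl]cyclohexa-1,3-diene-1,4,6-tricarboxylate (C5/C6 diastereomers; not isolated) | CCCCCCCCCCCCCCCCC1=C(C(=O)OC)C(/C(CCCCCCCCCCCCCCCC)=C/C(=O)OC)C(C(=O)OC)C(C(=O)OC(C)(C)C)=C1 | intermediate
17 | rac-(3aS,7aS)-7-tert-butyl 2,4-dimethyl 3,5-dihexadecyl-1-oxo-3a,7a-dihydro-1H-indene-2,4,7-tricarboxylate (cis-fused; both enantiomers written) | CCCCCCCCCCCCCCCCC1=C(C(=O)OC)[C@@H]2C(CCCCCCCCCCCCCCCC)=C(C(=O)OC)C(=O)[C@@H]2C(C(=O)OC(C)(C)C)=C1.CCCCCCCCCCCCCCCCC1=C(C(=O)OC)[C@H]2C(CCCCCCCCCCCCCCCC)=C(C(=O)OC)C(=O)[C@H]2C(C(=O)OC(C)(C)C)=C1 | intermediate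
18 | rac-(3aR,4R,7R,7aS)-7-tert-butyl 2,4-dimethyl 3,5-dihexadecyl-1-oxo-3a,4,7,7a-tetrahydro-1H-indene-2,4,7-tricarboxylate (both enantiomers written) | CCCCCCCCCCCCCCCCC1=C[C@@H](C(=O)OC(C)(C)C)[C@H]2C(=O)C(C(=O)OC)=C(CCCCCCCCCCCCCCCC)[C@H]2[C@H]1C(=O)OC.CCCCCCCCCCCCCCCCC1=C[C@H](C(=O)OC(C)(C)C)[C@@H]2C(=O)C(C(=O)OC)=C(CCCCCCCCCCCCCCCC)[C@@H]2[C@@H]1C(=O)OC | intermediate
19 | rac-(3aR,4R,7R,7aS)-3,5-dihexadecyl-2,4-bis(methoxycarbonyl)-1-oxo-3a,4,7,7a-tetrahydro-1H-indene-7-carboxylic acid (both enantiomers written) | CCCCCCCCCCCCCCCCC1=C[C@@H](C(=O)O)[C@H]2C(=O)C(C(=O)OC)=C(CCCCCCCCCCCCCCCC)[C@H]2[C@H]1C(=O)OC.CCCCCCCCCCCCCCCCC1=C[C@H](C(=O)O)[C@@H]2C(=O)C(C(=O)OC)=C(CCCCCCCCCCCCCCCC)[C@@H]2[C@@H]1C(=O)OC | intermediate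
20 | 1-phenylethylamine (one enantiomer; the structures of 20 and 21 do not show the hand of the amine) | CC(N)c1ccccc1 | starting material
21 | 1-phenylethylammonium (3aR,4R,7R,7aS)-3,5-dihexadecyl-2,4-bis(methoxycarbonyl)-1-oxo-3a,4,7,7a-tetrahydro-1H-indene-7-carboxylate | CCCCCCCCCCCCCCCCC1=C[C@@H](C(=O)[O-])[C@H]2C(=O)C(C(=O)OC)=C(CCCCCCCCCCCCCCCC)[C@H]2[C@H]1C(=O)OC.CC([NH3+])c1ccccc1 | intermediate
22 | (3aR,4R,7R,7aS)-3,5-dihexadecyl-2,4-bis(methoxycarbonyl)-1-oxo-3a,4,7,7a-tetrahydro-1H-indene-7-carboxylic acid | CCCCCCCCCCCCCCCCC1=C[C@@H](C(=O)O)[C@H]2C(=O)C(C(=O)OC)=C(CCCCCCCCCCCCCCCC)[C@H]2[C@H]1C(=O)OC | target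

**Step count and risks**

Total step count: 12. Longest linear sequence: 9 (steps 1, 2, 3, 4, 8, 9, 10, 11, 12).

Step 8 is the most likely to fail. Proton shuttling between the anions could move the two ring-fusion hydrogens onto C2 and C3 and so aromatise ring B to an indanone. The dienolate of 14 could also add through the carbon next to the ketone, or the acylation could go to the conjugated C4 ester. The fallback replaces the anionic domino by two separate operations. Starting again from 14 and 9, Cs2CO3 in MeCN at 0 °C should bring about only the Michael addition and the Horner–Wadsworth–Emmons ring closure, so that cyclohexadiene 16 is isolated. Ring A is then closed through a titanium enolate (TiCl4, Bu3N, CH2Cl2, −78 °C; titanium-mediated Dieckmann condensation), in which no free basic enolate of the product builds up. The route is rejoined at 17, and no compound outside the list is made (F0).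

Step 9 is the second risk. The fully substituted diene termini may coordinate the chromium fragment too slowly, and at the temperature needed the dihydroindenone may isomerise or the ester-conjugated C2=C3 bond may be reduced. The fallback is a dissolving-metal reduction. Starting from 17, the enone ester is masked as its potassium enolate (KN(SiMe3)2, THF, −78 °C). The diene diester is then reduced with Li in NH3/THF at −78 °C (Birch-type 1,4-reduction of a conjugated dienoate). The ester enolates are protonated kinetically with solid NH4Cl at −78 °C from the convex face. The route is rejoined at 18, and no compound outside the list is made (F0).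

Step 11 is the third risk. The waxy salt may not crystallise, the crystals may not be enriched, or the amine may add slowly to the enone. The fallback separates the enantiomers one step earlier and without a resolving agent. Starting from 18, preparative chromatography on a chiral stationary phase (amylose tris(3,5-dimethylphenylcarbamate), hexane/2-propanol) should give 7-tert-butyl 2,4-dimethyl (3aR,4R,7R,7aS)-3,5-dihexadecyl-1-oxo-3a,4,7,7a-tetrahydro-1H-indene-2,4,7-tricarboxylate F1. Treatment of F1 with TFA/CH2Cl2 as in step 10 then gives 22 directly.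

**Further compounds**

F0 | step 8 | none | none
F0 | step 9 | none | none
F1 | step 11 | 7-tert-butyl 2,4-dimethyl (3aR,4R,7R,7aS)-3,5-dihexadecyl-1-oxo-3a,4,7,7a-tetrahydro-1H-indene-2,4,7-tricarboxylate | CCCCCCCCCCCCCCCCC1=C[C@@H](C(=O)OC(C)(C)C)[C@H]2C(=O)C(C(=O)OC)=C(CCCCCCCCCCCCCCCC)[C@H]2[C@H]1C(=O)OC
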